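**Plan**

1. Retrosynthetic cuts, in order: the C8=C9 enol ester (olefination of a C9 aldehyde); C10–C9 and C5–C6 (vinyl and acetonyl precursors on an enone); then C5 is excised from ring A, contracting the cycloheptenone to a bicyclo[3.3.1]nonan-3-one; C2–C14 and O–C15 (oxa-Diels–Alder); C11–C12 (conjugate addition to 3-methylcyclohexenone).
2. Forward: a cyclohexanone carrying C1, C2, C3, C4, C10, C11 is made first; rings B and C close together in one intramolecular oxa-Diels–Alder reaction; ring A closes last, when C5 is inserted as dibromocarbene between C4 and C10.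
3. Enabling feature: in ring A the carbonyl carbon C4 is flanked by C5, and C5 is bonded to C10. Ring A without C5 is a six-membered ketone whose C4=C10 enol ether accepts the missing atom, and the bromine that arrives with C5 is the handle for the C5–C6 bond.
4. Helpers: the silyl enol ether (activation), the fused cyclopropane (temporary ring) and the C5 bromine are all consumed by the end of step 7.
5. Stereochemistry: C11 from catalytic asymmetric conjugate addition; C2 and C14 from the tether in the cycloaddition; C3 from convex-face hydrogenation (locked by ring C); C10 from convex-face cuprate addition; C5 from protonation cis to the vinyl group; the (E)-enol ester from the Wittig step.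
6. Locants used throughout: ring A = C1, C2, C3, C4 (C=O), C5, C10, C11; ring B = C1, C2, C14, C13, C12, C11; ring C = C2, C3, C18, O, C15, C14; C20 = methyl on C11; C6, C7, C19 = acetonyl on C5; C9=C8 = enol ester vinyl on C10.

Key step: step 6

Assumption: the antipode of the chiral NHC ligand in step 1 is the one that gives (R)-4; the sense of induction would be confirmed on 4 before the route is continued.

**Route**

Step 1
Reactants: 1 3-methylcyclohex-2-en-1-one; 2 5-bromo-2-methylpent-2-ene
Product: 4 (R)-3-methyl-3-(4-methylpent-3-en-1-yl)cyclohexan-1-one, via Grignard reagent 3 (not isolated)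
Conditions: Mg, Et2O, reflux; then 1, Cu(OTf)2 (3 mol %), chiral hydroxyalkyl-imidazolinium salt (NHC precursor, 4 mol %), Et2O, 0 °C; aq NH4Cl
Reagents that add atoms: none
Why: Copper-catalysed asymmetric conjugate addition of a Grignard reagent to a β-substituted cyclohexenone, in which the chiral NHC–copper complex differentiates the enone faces and sets the quaternary centre C11, from which all later stereocentres are relayed.

Step 2
Reactants: 4
Product: 5 (2Z,5S)-2-(hydroxymethylene)-5-methyl-5-(4-methylpent-3-en-1-yl)cyclohexan-1-one
Conditions: NaH, HCO2Et, EtOH (cat.), THF, 0 °C to rt; 1 M HCl work-up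
Reagents that add atoms: ethyl formate, CCOC=O
Why: Crossed Claisen condensation (α-formylation) under equilibrating conditions should place the formyl carbon C18 on the unhindered C3 methylene and not on the neopentyl C10 methylene; no stereocentre is formed.

Step 3
Reactants: 5
Product: 7 tricyclic vinylogous ester (six-membered ring C1, C2, C3, C4, C10, C11 with C4 ketone; rings B and C closed; C3=C18 enol ether; C2, C11, C14 as in the target), via formyl enone 6 (not isolated)
Conditions: DDQ (1.1 equiv), 1,4-dioxane, rt; then toluene, 80 °C
Reagents that add atoms: none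
Why: DDQ dehydrogenation of the β-keto aldehyde enol gives the 2-formylcyclohex-2-enone 6, a 1-oxadiene (O=C18–C3=C2) that should undergo intramolecular inverse-electron-demand oxa-Diels–Alder reaction with the trisubstituted alkene (electrophilic C2 to C14, oxygen to the dimethyl-bearing C15), and the three-atom tether from C11 can reach C2 only on its own face and only with a cis B/C fusion, which sets C2 and C14.

Step 4
Reactants: 7
Product: 8 tricyclic ketone (bicyclo[3.3.1]nonan-3-one fused to the 2,2-dimethyltetrahydropyran ring C; C2, C3, C11, C14 as in the target)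
Conditions: H2 (1 atm), 10% Pd/C, EtOAc, rt
Reagents that add atoms: none
Why: Heterogeneous hydrogenation of the β-alkoxy enone C=C from the convex face (away from the C12–C14 bridge) should give C3–H cis to C2–H, the only C3 configuration that lets ring C adopt a chair, so this epimerisable centre is also thermodynamically secured.

Step 5
Reactants: 8
Product: 9 trimethylsilyl enol ether of 8 with the C4=C10 double bond
Conditions: LiN(i-Pr)2, Me3SiCl (internal quench), THF, −78 °C; Et3N/pentane work-up
Reagents that add atoms: chlorotrimethylsilane, C[Si](C)(C)Cl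
Why: Kinetic enolisation with a hindered amide base under internal silyl quench should remove a proton from the C10 methylene in preference to the C3 methine, giving the less substituted silyl enol ether without equilibration; no stereocentre is affected.

Step 6
Reactants: 9
Product: 11 5-bromo enone (tricyclic 5-bromocyclohept-5(10)-en-4-one; rings A, B and C complete), via dibromocyclopropane 10 (not isolated)
Conditions: CHBr3, KOt-Bu, pentane, −30 °C to rt; then toluene, 80 °C
Reagents that add atoms: bromoform, BrC(Br)Br
Why: Dibromocarbene from CHBr3/KOt-Bu should add in a concerted [2+1] fashion to the electron-rich C4=C10 enol ether from the convex face to give the 1-silyloxy-7,7-dibromobicyclo[4.1.0]heptane unit of 10; ionisation of the bromide syn to the six-membered ring, assisted by the silyloxy donor, triggers disrotatory two-electron electrocyclic opening to a 2-bromo-oxyallyl cation, and loss of Me3SiBr leaves the 2-bromocyclohept-2-enone. The closest known reaction type is the dihalocarbene ring enlargement of cyclic silyl enol ethers to 2-halocycloalk-2-enones. The three-membered ring closes by cheletropic addition, and ring A is closed by cleavage of the shared C4–C10 bond of the fused cyclopropane, i.e. by one-carbon insertion and not by end-to-end cyclisation, so no medium-ring entropy penalty is paid. No stereocentre is created (C5 and C10 become sp2 and both cyclopropane centres are lost), and C2, C3, C11 and C14 are untouched. The step needs the new carbon to enter between C4 and C10 and not between C4 and C3, which the position of the enol ether double bond in 9 fixes, and it needs cleavage of the internal and not an external cyclopropane bond, which the inward rotation of the ring residues (departure of the endo bromide) and the oxygen lone pair secure.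

Step 7
Reactants: 11
Product: 12 5-(2-methylallyl) enone (tricyclic cyclohept-5(10)-en-4-one with CH2C(CH3)=CH2 on C5)
Conditions: tributyl(2-methylallyl)stannane, Pd2(dba)3 (2.5 mol %), AsPh3 (10 mol %), CuI (10 mol %), NMP, 50 °C
Reagents that add atoms: tributyl(2-methylallyl)stannane, CCCC[Sn](CCCC)(CCCC)CC(C)=C
Why: Stille coupling of an α-bromo enone (oxidative addition of zerovalent palladium into C5–Br, tin-to-palladium transfer of the methallyl group, reductive elimination) leaves the enone and all stereocentres untouched, and both ends of the methallyl group give the same product.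

Step 8
Reactants: 12
Product: 14 5-(2-methylallyl)-10-vinyl ketone (C5–H and vinyl on the convex face, methallyl trans to vinyl; C2, C3, C5, C10, C11, C14 as in the target), via silyl enol ether 13 (not isolated)
Conditions: CH2=CHMgBr, CuBr·SMe2 (10 mol %), Me3SiCl, HMPA, THF, −78 to −40 °C; then 1 M HCl, THF, 0 °C
Reagents that add atoms: vinylmagnesium bromide, C=C[Mg]Br; chlorotrimethylsilane, C[Si](C)(C)Cl (silicon is retained only in 13)
Why: Silyl-chloride-accelerated copper-catalysed 1,4-addition of a vinyl Grignard reagent should deliver the vinyl group to C10 from the convex face of the bridged bicycle (the side of the C11 methyl, away from the C12–C14 bridge and its axial C13–H), and protonation of the silyl enol ether at C5 from the same open face should place the methallyl chain trans to the vinyl group, C5 remaining epimerisable if correction is needed.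

Step 9
Reactants: 14
Product: 15 keto aldehyde (10-formyl-5-(2-oxopropyl) tricyclic ketone; stereocentres as in the target)
Conditions: O3, CH2Cl2–MeOH, −78 °C; then Me2S, −78 °C to rt
Reagents that add atoms: ozone, [O-][O+]=O
Why: Ozonolysis with reductive work-up cleaves both terminal alkenes in one operation, the vinyl group giving the C9 aldehyde and the 1,1-disubstituted methallyl alkene the C7 methyl ketone, under neutral conditions that preserve the epimerisable centres C3, C5 and C10.

Step 10
Reactants: 16 3-methylbut-2-enoyl chloride
Product: 17 chloromethyl 3-methylbut-2-enoate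
Conditions: paraformaldehyde, ZnCl2 (cat.), neat, 80 °C
Reagents that add atoms: paraformaldehyde (formaldehyde unit), C=O
Why: Lewis-acid-catalysed insertion of formaldehyde into the acyl chloride C–Cl bond (chloromethyl ester formation) is a standard preparation of this ester class.

Step 11
Reactants: 17
Product: 18 {[(3-methylbut-2-enoyl)oxy]methyl}triphenylphosphonium chloride
Conditions: PPh3, toluene, 80 °C
Reagents that add atoms: triphenylphosphine, c1ccc(cc1)P(c1ccccc1)c1ccccc1
Why: SN2 quaternisation of triphenylphosphine by the activated chloromethyl ester gives the acyloxymethylphosphonium salt.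

Step 12
Reactants: 15; 18
Product: 20 vibsanin E, via ylide 19 (not isolated)
Conditions: K2CO3, 18-crown-6 (cat.), CH2Cl2, rt
Reagents that add atoms: none
Why: Wittig olefination in its acyloxymethylene-ylide (Anders–Gaßner) variant, in which the weakly basic ylide should react with the aldehyde and not with the two ketones and install the complete enol ester in one step, the (E)-isomer being separated from any (Z)-isomer.

**Compound list**

1 | 3-methylcyclohex-2-en-1-one | CC1=CC(=O)CCC1 | starting material
2 | 5-bromo-2-methylpent-2-ene | CC(C)=CCCBr | starting material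
3 | (4-methylpent-3-en-1-yl)magnesium bromide | CC(C)=CCC[Mg]Br | intermediate (not isolated)
4 | (R)-3-methyl-3-(4-methylpent-3-en-1-yl)cyclohexan-1-one | CC(C)=CCC[C@@]1(C)CCCC(=O)C1 | intermediate
5 | (2Z,5S)-2-(hydroxymethylene)-5-methyl-5-(4-methylpent-3-en-1-yl)cyclohexan-1-one | CC(C)=CCC[C@@]1(C)CC/C(=C/O)C(=O)C1 | intermediate
6 | (4S)-4-methyl-4-(4-methylpent-3-en-1-yl)-6-oxocyclohex-1-ene-1-carbaldehyde | CC(C)=CCC[C@@]1(C)CC=C(C=O)C(=O)C1 | intermediate (not isolated)
7 | tricyclic vinylogous ester (C4 ketone, C3=C18 enol ether, rings B and C closed) | O=C1C2=COC(C)(C)[C@@H]3CC[C@@](C)(C[C@@H]32)C1 | intermediate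
8 | tricyclic ketone (bicyclo[3.3.1]nonan-3-one fused to ring C) | O=C1[C@@H]2COC(C)(C)[C@@H]3CC[C@@](C)(C[C@@H]32)C1 | intermediate
9 | C4=C10 trimethylsilyl enol ether of 8 | C[Si](C)(C)OC=1[C@@H]2COC(C)(C)[C@@H]3CC[C@@](C)(C[C@@H]32)C=1 | intermediate
10 | 5,5-dibromo-4-(trimethylsilyloxy) cyclopropane adduct (C4–C5–C10 ring, CBr2 on the convex face) | C[Si](C)(C)O[C@]14[C@@H]2COC(C)(C)[C@@H]3CC[C@@](C)(C[C@@H]32)[C@H]1C4(Br)Br | intermediate (not isolated)
11 | 5-bromo enone (tricyclic 5-bromocyclohept-5(10)-en-4-one) | BrC=1C(=O)[C@@H]2COC(C)(C)[C@@H]3CC[C@@](C)(C[C@@H]32)C1 | intermediate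
12 | 5-(2-methylallyl) enone | CC(=C)CC=1C(=O)[C@@H]2COC(C)(C)[C@@H]3CC[C@@](C)(C[C@@H]32)C1 | intermediate
13 | C4=C5 trimethylsilyl enol ether, 5-(2-methylallyl), 10-vinyl | CC(=C)CC1=C(O[Si](C)(C)C)[C@@H]2COC(C)(C)[C@@H]3CC[C@@](C)(C[C@@H]32)[C@H]1C=C | intermediate (not isolated)
14 | 5-(2-methylallyl)-10-vinyl ketone (trans) | CC(=C)C[C@@H]1C(=O)[C@@H]2COC(C)(C)[C@@H]3CC[C@@](C)(C[C@@H]32)[C@H]1C=C | intermediate
15 | 10-formyl-5-(2-oxopropyl) ketone (keto aldehyde) | CC(=O)C[C@@H]1C(=O)[C@@H]2COC(C)(C)[C@@H]3CC[C@@](C)(C[C@@H]32)[C@H]1C=O | intermediate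
16 | 3-methylbut-2-enoyl chloride | CC(C)=CC(Cl)=O | starting material
17 | chloromethyl 3-methylbut-2-enoate | CC(C)=CC(=O)OCCl | intermediate
18 | {[(3-methylbut-2-enoyl)oxy]methyl}triphenylphosphonium chloride | CC(C)=CC(=O)OC[P+](c1ccccc1)(c1ccccc1)c1ccccc1.[Cl-] | intermediate
19 | {[(3-methylbut-2-enoyl)oxy]methylene}triphenylphosphorane | CC(C)=CC(=O)OC=P(c1ccccc1)(c1ccccc1)c1ccccc1 | intermediate (not isolated)
20 | vibsanin E | CC(=O)C[C@@H]1C(=O)[C@@H]2COC(C)(C)[C@@H]3CC[C@@](C)(C[C@@H]32)[C@H]1/C=C/OC(=O)C=C(C)C | target

**Step count and risks**

Total steps: 12. Longest linear sequence: 10 (steps 1–9 and 12).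

Steps most likely to fail:

1. Step 5. What may go wrong: competing abstraction of the C3 methine proton, which is activated by the β-oxygen, would give the wrong enol ether and, after β-elimination of the C18 alkoxide, open ring C. Fallback, from 8 back to 12: the ring is enlarged by migratory aptitude instead of by enolate regiochemistry. Me3SiCHN2 with BF3·OEt2 (CH2Cl2, −78 °C) adds to the C4 carbonyl and the less substituted C10 methylene migrates, giving the C5-silyl ketone F1, which is protodesilylated on acidic work-up to the cycloheptanone F2. Kinetic enolisation at the now unhindered C5 methylene (LiN(i-Pr)2, Me3SiCl) gives the C4=C5 silyl enol ether F3, and Pd(OAc)2 in MeCN dehydrosilylates it to the enone F4. Iodine in pyridine/CH2Cl2 gives the 5-iodo enone F5, which takes the place of 11 in the coupling of step 7 and gives 12.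

2. Step 8. What may go wrong: sluggish 1,4-addition of the cuprate to the α-substituted, β-neopentyl enone, and incomplete facial control in the protonation at C5. Fallback, from 12 back to 15: a small stabilised carbon nucleophile is added under equilibrating conditions. Nitromethane with DBU (MeCN, rt) gives in a Michael addition the 10-(nitromethyl) ketone F6, with C5 and C10 free to settle in the trans arrangement. NaOMe in MeOH converts it to the sodium nitronate F7, and ozonolysis (−78 °C, then Me2S) cleaves the nitronate C=N and the methallyl C=C together to give 15.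

3. Step 12. What may go wrong: formation of the (Z)-enol ester beside the (E)-isomer, and base-induced epimerisation at C10 or aldol closure of 15 during the olefination. Fallback, from 15 back to 20: the aldehyde alone is homologated without base by a Takai-type boron olefination (CrCl2, Cl2CHBpin, LiI, THF, rt), which is (E)-selective and inert to ketones, to the (E)-alkenyl pinacolboronate F8. KHF2 in MeOH–H2O gives the potassium trifluoroborate F9, and copper-catalysed oxidative Chan–Lam-type coupling with 3-methylbut-2-enoic acid (CuBr, DMAP, 4 Å sieves, O2, CH2Cl2) transfers the alkenyl group to the carboxylate oxygen with retention of geometry to give 20.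

Further compounds

F1 | step 5 | C5-trimethylsilyl cycloheptanone (C5 configuration undefined) | C[Si](C)(C)C1C(=O)[C@@H]2COC(C)(C)[C@@H]3CC[C@@](C)(C[C@@H]32)C1
F2 | step 5 | tricyclic cycloheptan-4-one (C5 and C10 unsubstituted) | C1C(=O)[C@@H]2COC(C)(C)[C@@H]3CC[C@@](C)(C[C@@H]32)C1
F3 | step 5 | C4=C5 trimethylsilyl enol ether of F2 | C1=C(O[Si](C)(C)C)[C@@H]2COC(C)(C)[C@@H]3CC[C@@](C)(C[C@@H]32)C1
F4 | step 5 | tricyclic cyclohept-5(10)-en-4-one | C=1C(=O)[C@@H]2COC(C)(C)[C@@H]3CC[C@@](C)(C[C@@H]32)C1
F5 | step 5 | 5-iodo enone | IC=1C(=O)[C@@H]2COC(C)(C)[C@@H]3CC[C@@](C)(C[C@@H]32)C1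
F6 | step 8 | 5-(2-methylallyl)-10-(nitromethyl) ketone | CC(=C)C[C@@H]1C(=O)[C@@H]2COC(C)(C)[C@@H]3CC[C@@](C)(C[C@@H]32)[C@H]1C[N+](=O)[O-]
F7 | step 8 | sodium nitronate of F6 | CC(=C)C[C@@H]1C(=O)[C@@H]2COC(C)(C)[C@@H]3CC[C@@](C)(C[C@@H]32)[C@H]1C=[N+]([O-])[O-].[Na+]
F8 | step 12 | (E)-alkenyl pinacolboronate on C10 | CC(=O)C[C@@H]1C(=O)[C@@H]2COC(C)(C)[C@@H]3CC[C@@](C)(C[C@@H]32)[C@H]1/C=C/B1OC(C)(C)C(C)(C)O1
F9 | step 12 | potassium (E)-alkenyltrifluoroborate on C10 | CC(=O)C[C@@H]1C(=O)[C@@H]2COC(C)(C)[C@@H]3CC[C@@](C)(C[C@@H]32)[C@H]1/C=C/[B-](F)(F)F.[K+]
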